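Draw the zero line.

in all of them: free catalyst 1 mol%
- oak: starting material 0.50 mM; reagent 1.5 equiv; run made earlier
- ash: starting material 0.50 mM; reagent 1 equiv; run made earlier
- alder: starting material 0.50 mM; reagent 2.2 equiv; run made earlier
- larch: starting material 0.25 mM; reagent 1.5 equiv; run made earlier
- amber: starting material 0.50 mM; reagent 1.50 equiv; one stirred flow tank at steady state, fed with the mixture as stated, mean residence time 2.5 min
- teal: starting material 0.50 mM; reagent 1.50 equiv; everything together in a closed stirred flask, run for 2.5 min; time 2.5 min
- green: starting material 0.50 mM; reagent 1.50 equiv; one stirred flow tank at steady state, fed with the mixture as stated, mean residence time 25.0 min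
- grey: starting material 0.50 mM (fed, over 2.00 min); reagent 1.50 equiv; a stirred flask in which starting material is dosed at a steady rate over 2.00 min without added volume, worked up at 2.5 min; time 2.5 min

oak run (percent of the starting material charged)

| time / min | target / % | starting material / % |
|---|---|---|
| 0.667 | 19 | 80 |
| 1.33 | 33 | 66 |
| 2.00 | 47 | 53 |
| 2.50 | 57 | 42 |

ash run (percent of the starting material charged)

| time / s | target / % | starting material / % |
|---|---|---|
| 25.0 | 9 | 88 |
| 50.0 | 17 | 81 |
| 60.0 | 20 | 82 |
| 90.0 | 32 | 68 |

alder run (percent of the starting material charged)

| time / s | target / % | starting material / % |
|---|---|---|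
| 25.0 | 15 | 87 |
| 50.0 | 26 | 74 |
| 60.0 | 29 | 70 |
| 90.0 | 45 | 54 |

larch run (percent of the starting material charged)

| time / s | target / % | starting material / % |
|---|---|---|
| 12.0 | 3 | 93 |
| 30.0 | 7 | 93 |
| 60.0 | 14 | 85 |
| 90.0 | 21 | 81 |

(readings scatter by 1.5 percentage points)

- the stated concentrations are those of everything mixed, before any reaction; amounts are the same in each set-up
- the feed brings no volume worth counting
- the earlier runs were made in a closed, stirred flask

- the set-up with the highest amount of target at the outlet or at the end, in percent of the starting material put in ("none" if the first two lie within 2 percentage points) (amber / teal / green / grey / none)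
- amount of target at the outlet or at the end, in percent of the starting material put in, amber
- amount of target at the outlet or at the end, in percent of the starting material put in, teal
- amount of target at the outlet or at the end, in percent of the starting material put in, green
- amount of target at the outlet or at the end, in percent of the starting material put in, grey

**Zero line.** Take as zero of the scale the zero-order case, in which the rate ignores [starting material], so that closed flask, tank and dosed flask give the same target after the same time. Read oak, the closed flask with the recipe asked about, at 2.50 min: 57% of target means a zero-order clock, the time the whole charge would take at that mean rate, of 4.39 min. Keep larch's clock too, 7.14 min at 90.0 s, which runs slower than oak's with the charge cut to half.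

**Tank beside flask.** Set amber, the stirred tank, beside teal, the closed flask: same recipe, same 2.5 min. Teal repeats oak, so reckon it at 56.9%. Amber's balance says that target at the outlet equals residence time times the rate at outlet composition, so amber works at oak's late rate, and oak's late clock, read from 1.33 min to 2.50 min with the scatter of 1.5 percentage points in each reading, is 4.87 min, longer than the mean one. Amber therefore ends lower, at 51.3% by my reckoning. Give grey the late clock as well, as a guess of my own, since its starting material enters over 2.00 min and the flask begins without any. Green lasts 5.70 clocks, more than any other set-up, so name it best.

**The flask.** The forecast, “Green, with ten times the residence time, nearly completes”, gives 49% for amber, 57% for teal, 95% for green and 47% for grey, and its figures for amber and grey lie under mine. The flasks give 93.1% for green, the best, then 56.9% for teal, 47.8% for amber and 46.3% for grey.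

    catalyst intermediate C ⇌ released group + catalyst intermediate D (K = 0.00130 M, k = 3.20 s⁻¹)
    catalyst intermediate B ⇌ catalyst intermediate C (K = 22.0, k = 3.10 s⁻¹)
    reagent + free catalyst ⇌ catalyst intermediate A (K = 260 L mol⁻¹, k = 1700 L mol⁻¹ s⁻¹)
    starting material + catalyst intermediate A ⇌ catalyst intermediate B (K = 14000 L mol⁻¹, k = 1.60 × 10⁵ L mol⁻¹ s⁻¹)
    catalyst intermediate D → free catalyst + target (k = 3.80 s⁻¹)

**Stretched clock.** Grey's [starting material] peaks at 0.319 mM, below the 0.50 mM that teal starts from. Its result is a clock of 5.39 min, stretched 1.23 times over oak's. Stretch larch's clock by the same factor to 8.78 min, and 2.5 min buys 28.5%; the flask dosed like grey and charged with 0.30 mM gives 29.7%.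

The earlier runs and the new flask come from a simulation for an exercise, and the scatter is random.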